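**Retrosynthetic overview**
- The target, 2-(4-hydroxyphenyl)ethyl heptatriacontanoate (acyl chain numbered C1 = ester carbonyl to C37 = methyl), is traced back to its O-benzyl ether; the phenol is unmasked last by hydrogenolysis.
- Key disconnection C15–C16: a Ni-electrocatalytic doubly decarboxylative coupling of two N-acyloxyphthalimides joins two carbons that both began as carboxyl-bearing carbons (like polarity) as primary alkyl radicals, the reductive counterpart of a mixed Kolbe coupling.
- Enabling feature: C15 and C16 are plain CH2 groups inside the unbranched, saturated chain C2–C37, fourteen or more bonds from the only functional groups (ester at C1, phenol) and with no stereocentre anywhere. Each is therefore available as a non-stabilised primary radical from a commercial acid one carbon longer (C16 diacid half-ester, C23 acid).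
- The C16 partner comes from mono-tert-butyl hexadecanedioate and 2-[4-(benzyloxy)phenyl]ethanol (esterification, tert-butyl acidolysis, N-hydroxyphthalimide ester); the C23 partner is the N-hydroxyphthalimide ester of tricosanoic acid.
- No ring is formed: the only ring, the 1,4-disubstituted benzene ring, is bought intact in the tyrosol unit.

Key step: step 5

Remark: the target is achiral, so no stereocontrol is needed; compounds 1, 2 and 6 are taken as commercial.

**Step 1**
Reactants: 1 16-(tert-butoxy)-16-oxohexadecanoic acid; 2 2-[4-(benzyloxy)phenyl]ethanol
Product: 3 1-tert-butyl 16-{2-[4-(benzyloxy)phenyl]ethyl} hexadecanedioate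
Conditions: DIC, DMAP (cat.), CH2Cl2, 0 °C to rt
Reagents that add atoms: none
Why: Steglich-type carbodiimide esterification of an unhindered acid with a primary alcohol should proceed cleanly, and the tert-butyl ester and aryl benzyl ether are inert to it.

**Step 2**
Reactants: 3 1-tert-butyl 16-{2-[4-(benzyloxy)phenyl]ethyl} hexadecanedioate
Product: 4 16-{2-[4-(benzyloxy)phenyl]ethoxy}-16-oxohexadecanoic acid
Conditions: TFA/CH2Cl2 (1:4), 0 °C to rt
Reagents that add atoms: none
Why: Acidolysis of the tert-butyl ester by alkyl–oxygen cleavage (loss of the tert-butyl cation as isobutene) should leave the primary alkyl ester and the aryl benzyl ether untouched under short exposure to anhydrous TFA.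

**Step 3**
Reactants: 4 16-{2-[4-(benzyloxy)phenyl]ethoxy}-16-oxohexadecanoic acid
Product: 5 1-{2-[4-(benzyloxy)phenyl]ethyl} 16-(1,3-dioxoisoindolin-2-yl) hexadecanedioate
Conditions: N-hydroxyphthalimide, DIC, DMAP (cat.), CH2Cl2, rt
Reagents that add atoms: N-hydroxyphthalimide, O=C1c2ccccc2C(=O)N1O
Why: Carbodiimide-mediated active-ester formation should give the redox-active N-acyloxyphthalimide, since the O-acylisourea is intercepted by the acidic N-hydroxy imide while the distal ester and ether do not react.

**Step 4**
Reactants: 6 tricosanoic acid
Product: 7 1,3-dioxoisoindolin-2-yl tricosanoate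
Conditions: N-hydroxyphthalimide, DIC, DMAP (cat.), CH2Cl2/THF, rt
Reagents that add atoms: N-hydroxyphthalimide, O=C1c2ccccc2C(=O)N1O
Why: The same carbodiimide-mediated active-ester formation should convert the unfunctionalised fatty acid into its redox-active ester.

**Step 5**
Reactants: 5 1-{2-[4-(benzyloxy)phenyl]ethyl} 16-(1,3-dioxoisoindolin-2-yl) hexadecanedioate; 7 1,3-dioxoisoindolin-2-yl tricosanoate
Product: 8 2-[4-(benzyloxy)phenyl]ethyl heptatriacontanoate
Conditions: 7 (3 equiv), NiCl2·6H2O (20 mol%), 2,2':6',2''-terpyridine (20 mol%), AgNO3 (0.3 equiv), NaI, DMF/THF, Mg(+)/RVC(−), undivided cell, constant current, 30 °C; dilute aq. HCl work-up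
Reagents that add atoms: none
Why: Cathodically generated low-valent nickel–terpyridine species should transfer single electrons to both N-acyloxyphthalimides, each radical anion fragmenting with loss of phthalimide anion and CO2 to a non-stabilised primary alkyl radical (the C15 ester-bearing radical from 5, the docosyl radical from 7); one radical is captured by nickel, the second converts the alkylnickel into a dialkylnickel(III) species, and reductive elimination forms the C15–C16 bond. The closest known reaction type is the Ni-electrocatalytic doubly decarboxylative C(sp3)–C(sp3) coupling of two redox-active esters, which has been shown for primary–primary pairs. The step closes no ring and creates no stereocentre. The selectivity it needs is cross- over homo-coupling, which is only statistical for two unactivated primary radicals; it is secured by the threefold excess of the cheap partner 7, so that 5 is consumed mainly in the cross-product, and by the polarity gap between the hydrocarbon homodimer, the mono-ester 8 and the C30 diester homodimer, which should make separation simple. Chemoselectivity follows from the reducing conditions, which should leave the alkyl ester and the electron-rich benzyloxyarene intact (an anodic Kolbe variant would endanger the arene), while the silver-coated cathode formed from AgNO3 suppresses direct reduction of the active esters.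

**Step 6**
Reactants: 8 2-[4-(benzyloxy)phenyl]ethyl heptatriacontanoate
Product: 9 2-(4-hydroxyphenyl)ethyl heptatriacontanoate
Conditions: H2 (1 atm), 10% Pd/C, THF/EtOAc, 40 °C
Reagents that add atoms: none
Why: Palladium-catalysed hydrogenolysis should cleave only the benzylic C–O bond of the aryl benzyl ether, because the ester oxygen sits on a homobenzylic (not benzylic) carbon and nothing else is reducible.

**Compound list**
1 | 16-(tert-butoxy)-16-oxohexadecanoic acid (mono-tert-butyl hexadecanedioate) | CC(C)(C)OC(=O)CCCCCCCCCCCCCCC(=O)O | starting material
2 | 2-[4-(benzyloxy)phenyl]ethanol | OCCc1ccc(OCc2ccccc2)cc1 | starting material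
3 | 1-tert-butyl 16-{2-[4-(benzyloxy)phenyl]ethyl} hexadecanedioate | CC(C)(C)OC(=O)CCCCCCCCCCCCCCC(=O)OCCc1ccc(OCc2ccccc2)cc1 | intermediate
4 | 16-{2-[4-(benzyloxy)phenyl]ethoxy}-16-oxohexadecanoic acid | OC(=O)CCCCCCCCCCCCCCC(=O)OCCc1ccc(OCc2ccccc2)cc1 | intermediate
5 | 1-{2-[4-(benzyloxy)phenyl]ethyl} 16-(1,3-dioxoisoindolin-2-yl) hexadecanedioate | O=C(CCCCCCCCCCCCCCC(=O)OCCc1ccc(OCc2ccccc2)cc1)ON1C(=O)c2ccccc2C1=O | intermediate
6 | tricosanoic acid | CCCCCCCCCCCCCCCCCCCCCCC(=O)O | starting material
7 | 1,3-dioxoisoindolin-2-yl tricosanoate | CCCCCCCCCCCCCCCCCCCCCCC(=O)ON1C(=O)c2ccccc2C1=O | intermediate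
8 | 2-[4-(benzyloxy)phenyl]ethyl heptatriacontanoate | CCCCCCCCCCCCCCCCCCCCCCCCCCCCCCCCCCCCC(=O)OCCc1ccc(OCc2ccccc2)cc1 | intermediate
9 | 2-(4-hydroxyphenyl)ethyl heptatriacontanoate | CCCCCCCCCCCCCCCCCCCCCCCCCCCCCCCCCCCCC(=O)OCCc1ccc(O)cc1 | target

**Step count and risks**
Total steps: 6. Longest linear sequence: 5 (steps 1, 2, 3, 5, 6).

Steps most likely to fail:

1. Step 5. The two primary radicals are not differentiated, so homo-coupling competes statistically; the active esters may also be reduced or hydrolysed before coupling, and the waxy substrates may precipitate from the polar electrolyte and foul the cathode. The fallback sets out from 5 and comes back to the route at 8, replacing the second radical precursor by a preformed C22 nucleophile. Commercial 1-bromodocosane (CCCCCCCCCCCCCCCCCCCCCCBr) is converted with magnesium in THF into docosylmagnesium bromide F1, which is transmetallated with ZnCl2 (0.5 equiv) to didocosylzinc F2. Nickel-catalysed decarboxylative alkyl–alkyl Negishi-type coupling of 5 with F2 (NiCl2·glyme, 4,4'-di-tert-butyl-2,2'-bipyridine, THF/DMF, rt) should then form the same C15–C16 bond and give 8 without a statistical homo-coupling problem, the dialkylzinc being inert towards the alkyl ester.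

2. Step 6. Debenzylation may stall because the long-chain ester dissolves poorly and crystallises onto the catalyst. The fallback sets out from 8 and comes back at 9, giving up the protecting group instead of removing it. Saponification of 8 (KOH, THF/EtOH/H2O, reflux, then HCl) should give heptatriacontanoic acid F3. Chemoselective Mitsunobu esterification of F3 with unprotected tyrosol (OCCc1ccc(O)cc1; PPh3, DIAD, THF, 0 to 40 °C) should then give 9 directly: only the aliphatic hydroxyl is activated as the alkoxyphosphonium ion and the carboxylic acid, being far more acidic than the phenol, is the pronucleophile that reacts.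

3. Step 2. The acid may also remove or shift the benzyl group, or the tert-butyl cation may alkylate the electron-rich ring. The fallback sets out from 2 and comes back at 4, avoiding any acid-labile ester. Alcohol 2 is acylated with an excess (about 4 equiv) of commercial hexadecanedioic acid (OC(=O)CCCCCCCCCCCCCCC(=O)O) under DIC/DMAP in THF at 40 °C; statistical mono-esterification should give 4 directly. The unreacted diacid is removed by filtration from cold CH2Cl2 and the minor diester by chromatography. This fallback makes no new compound (F0).

**Further compounds**
F1 | step 5 | docosylmagnesium bromide | CCCCCCCCCCCCCCCCCCCCCC[Mg]Br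
F2 | step 5 | didocosylzinc | CCCCCCCCCCCCCCCCCCCCCC[Zn]CCCCCCCCCCCCCCCCCCCCCC
F3 | step 6 | heptatriacontanoic acid | CCCCCCCCCCCCCCCCCCCCCCCCCCCCCCCCCCCCC(=O)O
F0 | step 2 | none | none
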